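**Retrosynthetic overview**
- The target comes from one acid treatment that removes two aryl MOM ethers and a tert-butyl ester; the p-coumarate is put on the side-chain allylic alcohol by Mitsunobu acylation with the free acid.
- Key disconnection: the O1–C2 ether bond of the oxepine, made by a catalytic enantioselective 7-exo oxa-Michael addition of a (Z)-allylic alcohol to a trisubstituted β-aroylacrylate. This step closes the only ring that has to be built (both benzene rings are bought) and sets the (S) tetrasubstituted carbon.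
- The cyclisation precursor comes from a B-alkyl Suzuki coupling (C2–C3) of the 9-BBN adduct of a (Z)-dienediol with an α-bromo-β-aroylacrylate.
- The dienediol comes from propargyl alcohol, a side-chain Grignard reagent and vinyl bromide (directed anti-carbomagnesiation fixes Z); the side chain comes from SeO2 oxidation of homoprenyl bromide (fixes E).
- The bromo-aroylacrylate comes from 2',5'-dihydroxyacetophenone by MOM protection, SeO2 oxidation to the glyoxal and a bromo-Wittig reaction.

**Assumption:** the stereocentre in the SMILES is read as (S) (CIP order O > CO2H > CH2C(=O)Ar > ring CH2); the side-chain alkene and the cinnamate are both E. Oxepine numbering: O1, C2 (quaternary), C3, C4, C5=C6, C7.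

**Catalyst A (step 7):** 1-[3,5-bis(trifluoromethyl)phenyl]-3-(3,3-dimethyl-1-{[tris(4-methoxyphenyl)-λ5-phosphanylidene]amino}butan-2-yl)thiourea, SMILES (stereocentre left unspecified) COc1ccc(cc1)P(=NCC(NC(=S)Nc1cc(cc(c1)C(F)(F)F)C(F)(F)F)C(C)(C)C)(c1ccc(OC)cc1)c1ccc(OC)cc1. The facial sense of this new step cannot be known in advance; the first run shows which of the two mirror-image catalysts from tert-leucine is needed.

**Step 1**
Reactants: 1 5-bromo-2-methylpent-2-ene
Product: 2 (2E)-5-bromo-2-methylpent-2-en-1-ol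
Conditions: SeO2 (0.3 equiv), tBuOOH (2.5 equiv), salicylic acid (0.1 equiv), CH2Cl2, 0 °C → rt
Reagents that add atoms: selenium dioxide, O=[Se]=O; tert-butyl hydroperoxide, CC(C)(C)OO (terminal oxygen source that regenerates SeO2)
Why: Catalytic SeO2/tBuOOH allylic oxidation (ene reaction, then [2,3]-sigmatropic shift) oxidises the E-methyl group of the trisubstituted alkene selectively, which sets the (E)-CH2OH terminus of the side chain, and a primary alkyl bromide is inert to it.

**Step 2**
Reactants: 2 (2E)-5-bromo-2-methylpent-2-en-1-ol; 3 prop-2-yn-1-ol; 4 bromoethene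
Product: 7 (2E,6Z)-2-methyl-6-(prop-2-en-1-ylidene)hept-2-ene-1,7-diol, via alkoxide Grignard reagent 5 (not isolated), via vinylmagnesium chelate 6 (not isolated)
Conditions: 2 (1.5 equiv), iPrMgCl then Mg, THF, 0 → 40 °C; then 3 (pre-treated with iPrMgCl), CuI (10 mol%), THF/toluene, 0 → 45 °C; then 4 (3 equiv), Pd(PPh3)4 (3 mol%), 50 °C; aq NH4Cl
Reagents that add atoms: none
Why: A Normant-type alkoxide Grignard reagent adds to the magnesium alkoxide of propargyl alcohol by CuI-catalysed, alkoxide-directed anti-carbomagnesiation (alkyl to C2, magnesium to C3 inside a five-membered chelate), and the Kumada–Corriu coupling with vinyl bromide proceeds with retention, so the vinyl group ends cis to CH2OH and the Z-trisubstituted alkene is fixed.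

**Step 3**
Reactants: 8 1-(2,5-dihydroxyphenyl)ethan-1-one
Product: 9 1-[2,5-bis(methoxymethoxy)phenyl]ethan-1-one
Conditions: NaH (2.4 equiv), MOMCl (2.5 equiv), DMF, 0 °C → rt
Reagents that add atoms: chloromethyl methyl ether (MOMCl), COCCl
Why: Williamson-type O-alkylation of both phenoxides (NaH breaks the hydrogen bond of the ortho OH to the ketone) gives base-stable, acid-labile MOM ethers that block chromone and chromanone formation until the last step.

**Step 4**
Reactants: 9 1-[2,5-bis(methoxymethoxy)phenyl]ethan-1-one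
Product: 10 2-[2,5-bis(methoxymethoxy)phenyl]-2-oxoacetaldehyde
Conditions: SeO2 (1.2 equiv), 1,4-dioxane/H2O (30:1), 90 °C; toluene azeotrope to the free keto-aldehyde
Reagents that add atoms: selenium dioxide, O=[Se]=O
Why: Riley oxidation converts the methyl ketone, the only position with α-hydrogens, into the aryl glyoxal in a medium that is too weakly acidic to cleave aryl MOM ethers quickly.

**Step 5**
Reactants: 10 2-[2,5-bis(methoxymethoxy)phenyl]-2-oxoacetaldehyde; 11 tert-butyl (triphenyl-λ5-phosphanylidene)acetate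
Product: 13 tert-butyl (2Z)-4-[2,5-bis(methoxymethoxy)phenyl]-2-bromo-4-oxobut-2-enoate, via bromo ylide 12 (not isolated)
Conditions: 11, NBS (1.05 equiv), CH2Cl2, −20 °C; then 10, rt
Reagents that add atoms: N-bromosuccinimide, O=C1CCC(=O)N1Br
Why: Bromination of the stabilised ylide with NBS gives the bromo ylide in situ, and its Wittig reaction with the far more electrophilic aldehyde carbonyl puts the ester trans to the aroyl group as usual for stabilised ylides, which gives the (Z)-α-bromo enoate with bromine cis to the aroyl group.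

**Step 6**
Reactants: 7 (2E,6Z)-2-methyl-6-(prop-2-en-1-ylidene)hept-2-ene-1,7-diol; 13 tert-butyl (2Z)-4-[2,5-bis(methoxymethoxy)phenyl]-2-bromo-4-oxobut-2-enoate
Product: 15 tert-butyl (2E)-4-[2,5-bis(methoxymethoxy)phenyl]-2-[(3Z,7E)-9-hydroxy-4-(hydroxymethyl)-8-methylnona-3,7-dien-1-yl]-4-oxobut-2-enoate, via tris-boron alkylborane 14 (not isolated)
Conditions: 9-BBN (3.3 equiv), THF, 0 °C → rt; then 3 M aq K3PO4, then 13, PdCl2(dppf) (5 mol%), AsPh3 (10 mol%), DMF, rt; pH 7 work-up
Reagents that add atoms: none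
Why: 9-BBN hydroborates only the terminal CH=CH2 of the diene at the terminal carbon (the two OH groups are masked in situ as borinates and residual B–H is destroyed by the aqueous base before 13 is added), and the B-alkyl Suzuki–Miyaura coupling replaces the vinylic bromide with retention, so the new alkyl chain lies cis to the aroyl group and the (E)-aroylacrylate results.

**Step 7**
Reactants: 15 tert-butyl (2E)-4-[2,5-bis(methoxymethoxy)phenyl]-2-[(3Z,7E)-9-hydroxy-4-(hydroxymethyl)-8-methylnona-3,7-dien-1-yl]-4-oxobut-2-enoate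
Product: 16 tert-butyl (2S)-2-{2-[2,5-bis(methoxymethoxy)phenyl]-2-oxoethyl}-6-[(3E)-5-hydroxy-4-methylpent-3-en-1-yl]-2,3,4,7-tetrahydrooxepine-2-carboxylate
Conditions: catalyst A (10 mol%; the enantiomer that gives the (S)-ether), toluene (0.05 M), −20 °C → rt
Reagents that add atoms: none
Why: Proposed new method: a bifunctional iminophosphorane–thiourea catalyst promotes an enantioselective 7-exo-trig oxa-Michael addition in which the superbasic iminophosphorane activates the (Z)-allylic OH while the thiourea binds the aroyl and ester carbonyls, the alkoxide adds to C2 (β to the ketone, the normal regiochemistry of β-aroylacrylates) on one enantiotopic face inside the chiral ion pair to set the (S) tetrasubstituted ether carbon and close the oxepine, and the bound enolate is protonated to the CH2 ketone; the closest known reaction type is the iminophosphorane-catalysed intramolecular oxa-Michael addition of alcohols to β-monosubstituted unsaturated esters and amides giving tetrahydrofurans, tetrahydropyrans and oxepanes with a tertiary ether carbon, and what is new is the fully substituted β-carbon, the doubly activated acceptor and the unsaturated seven-membered ring.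

**Step 8**
Reactants: 16 tert-butyl (2S)-2-{2-[2,5-bis(methoxymethoxy)phenyl]-2-oxoethyl}-6-[(3E)-5-hydroxy-4-methylpent-3-en-1-yl]-2,3,4,7-tetrahydrooxepine-2-carboxylate; 17 (2E)-3-(4-hydroxyphenyl)prop-2-enoic acid
Product: 18 tert-butyl (2S)-2-{2-[2,5-bis(methoxymethoxy)phenyl]-2-oxoethyl}-6-[(3E)-5-{[(2E)-3-(4-hydroxyphenyl)prop-2-enoyl]oxy}-4-methylpent-3-en-1-yl]-2,3,4,7-tetrahydrooxepine-2-carboxylate
Conditions: 17 (1.5 equiv), PPh3, DIAD, THF, 0 °C → rt
Reagents that add atoms: none
Why: In this Mitsunobu esterification the carboxylic acid (pKa about 4.5) is engaged far ahead of the phenol (pKa about 10), so unprotected p-coumaric acid acylates the primary allylic alcohol by direct SN2 displacement without touching the alkene geometries or the remote stereocentre.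

**Step 9**
Reactants: 18 tert-butyl (2S)-2-{2-[2,5-bis(methoxymethoxy)phenyl]-2-oxoethyl}-6-[(3E)-5-{[(2E)-3-(4-hydroxyphenyl)prop-2-enoyl]oxy}-4-methylpent-3-en-1-yl]-2,3,4,7-tetrahydrooxepine-2-carboxylate
Product: 19 (2S)-2-[2-(2,5-dihydroxyphenyl)-2-oxoethyl]-6-[(3E)-5-{[(2E)-3-(4-hydroxyphenyl)prop-2-enoyl]oxy}-4-methylpent-3-en-1-yl]-2,3,4,7-tetrahydrooxepine-2-carboxylic acid
Conditions: TFA/CH2Cl2/H2O (9:10:1), 0 °C → rt, 2 h; cold evaporation, reverse-phase chromatography
Reagents that add atoms: none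
Why: Acidolysis with TFA cleaves the tert-butyl ester (E1 loss of isobutene) and both aryl MOM acetals in one operation, while the allylic cinnamate, the allylic ether of the oxepine and the quaternary β-alkoxy ketone centre (no base, so no retro-oxa-Michael) stay intact.

**Compound list**
1 | 5-bromo-2-methylpent-2-ene | CC(C)=CCCBr | starting material
2 | (2E)-5-bromo-2-methylpent-2-en-1-ol | OC/C(C)=C/CCBr | intermediate
3 | prop-2-yn-1-ol | C#CCO | starting material
4 | bromoethene | C=CBr | starting material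
5 | chloromagnesium (2E)-5-(bromomagnesio)-2-methylpent-2-en-1-olate | Cl[Mg]OC/C(C)=C/CC[Mg]Br | intermediate
6 | 4-[(3E)-5-(chloromagnesiooxy)-4-methylpent-3-en-1-yl]-2,5-dihydro-1,2-oxamagnesole | Cl[Mg]OC/C(C)=C/CCC1=C[Mg]OC1 | intermediate
7 | (2E,6Z)-2-methyl-6-(prop-2-en-1-ylidene)hept-2-ene-1,7-diol | C=C/C=C(\CO)CC/C=C(\C)CO | intermediate
8 | 1-(2,5-dihydroxyphenyl)ethan-1-one | CC(=O)c1cc(O)ccc1O | starting material
9 | 1-[2,5-bis(methoxymethoxy)phenyl]ethan-1-one | CC(=O)c1cc(OCOC)ccc1OCOC | intermediate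
10 | 2-[2,5-bis(methoxymethoxy)phenyl]-2-oxoacetaldehyde | O=CC(=O)c1cc(OCOC)ccc1OCOC | intermediate
11 | tert-butyl (triphenyl-λ5-phosphanylidene)acetate | CC(C)(C)OC(=O)C=P(c1ccccc1)(c1ccccc1)c1ccccc1 | starting material
12 | tert-butyl bromo(triphenyl-λ5-phosphanylidene)acetate | CC(C)(C)OC(=O)C(Br)=P(c1ccccc1)(c1ccccc1)c1ccccc1 | intermediate
13 | tert-butyl (2Z)-4-[2,5-bis(methoxymethoxy)phenyl]-2-bromo-4-oxobut-2-enoate | CC(C)(C)OC(=O)/C(Br)=C/C(=O)c1cc(OCOC)ccc1OCOC | intermediate
14 | 9-{(3Z,7E)-9-[(9-borabicyclo[3.3.1]nonan-9-yl)oxy]-4-{[(9-borabicyclo[3.3.1]nonan-9-yl)oxy]methyl}-8-methylnona-3,7-dien-1-yl}-9-borabicyclo[3.3.1]nonane | B1(CC/C=C(\COB2C3CCCC2CCC3)CC/C=C(\C)COB2C3CCCC2CCC3)C2CCCC1CCC2 | intermediate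
15 | tert-butyl (2E)-4-[2,5-bis(methoxymethoxy)phenyl]-2-[(3Z,7E)-9-hydroxy-4-(hydroxymethyl)-8-methylnona-3,7-dien-1-yl]-4-oxobut-2-enoate | CC(C)(C)OC(=O)/C(CC/C=C(\CO)CC/C=C(\C)CO)=C/C(=O)c1cc(OCOC)ccc1OCOC | intermediate
16 | tert-butyl (2S)-2-{2-[2,5-bis(methoxymethoxy)phenyl]-2-oxoethyl}-6-[(3E)-5-hydroxy-4-methylpent-3-en-1-yl]-2,3,4,7-tetrahydrooxepine-2-carboxylate | C/C(=C\CCC1=CCC[C@](CC(=O)c2cc(OCOC)ccc2OCOC)(C(=O)OC(C)(C)C)OC1)CO | intermediate
17 | (2E)-3-(4-hydroxyphenyl)prop-2-enoic acid (p-coumaric acid) | OC(=O)/C=C/c1ccc(O)cc1 | starting material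
18 | tert-butyl (2S)-2-{2-[2,5-bis(methoxymethoxy)phenyl]-2-oxoethyl}-6-[(3E)-5-{[(2E)-3-(4-hydroxyphenyl)prop-2-enoyl]oxy}-4-methylpent-3-en-1-yl]-2,3,4,7-tetrahydrooxepine-2-carboxylate | C/C(=C\CCC1=CCC[C@](CC(=O)c2cc(OCOC)ccc2OCOC)(C(=O)OC(C)(C)C)OC1)COC(=O)/C=C/c1ccc(O)cc1 | intermediate
19 | (2S)-2-[2-(2,5-dihydroxyphenyl)-2-oxoethyl]-6-[(3E)-5-{[(2E)-3-(4-hydroxyphenyl)prop-2-enoyl]oxy}-4-methylpent-3-en-1-yl]-2,3,4,7-tetrahydrooxepine-2-carboxylic acid (CNP0602535.2) | C/C(=C\CCC1=CCC[C@](CC(=O)c2cc(O)ccc2O)(C(=O)O)OC1)COC(=O)/C=C/c1ccc(O)cc1 | target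

**Totals**
- Total step count: 9.
- Longest linear sequence: 7 steps (steps 3, 4, 5, 6, 7, 8, 9 from 8); the side-chain branch is 6 steps (1, 2, 6, 7, 8, 9).

**Three steps most likely to fail**

Step 7 (the proposed new step). The risks are low conversion (the oxa-Michael addition to a fully substituted carbon is reversible), γ-deprotonation of the acceptor by the superbase, and insufficient enantioselectivity. The fallback uses known chemistry and sets out from 15. An achiral base (DBU, 20 mol%, toluene, rt) closes the ring without stereocontrol to the racemate tert-butyl (2RS)-2-{2-[2,5-bis(methoxymethoxy)phenyl]-2-oxoethyl}-6-[(3E)-5-hydroxy-4-methylpent-3-en-1-yl]-2,3,4,7-tetrahydrooxepine-2-carboxylate F8. The racemate is resolved by preparative supercritical-fluid chromatography on an amylose tris(3,5-dimethylphenylcarbamate) phase, and the (R)-enantiomer is returned to the DBU equilibration (retro-oxa-Michael and re-closure) and resolved again. The stereocentre then comes from resolution instead of catalysis, and the fallback comes back to the route at 16. Because it relies on the same ring closure, it answers poor enantioselectivity but not an unfavourable equilibrium.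

Step 2. The risks are the sparingly soluble alkoxide Grignard reagent and the three operations run in one flask. The fallback sets out from 2 (with 3).
- Silylation (TBSCl, imidazole, CH2Cl2) gives tert-butyl{[(2E)-5-bromo-2-methylpent-2-en-1-yl]oxy}dimethylsilane F1.
- Mg in THF gives the ordinary Grignard reagent bromo[(3E)-5-{[tert-butyl(dimethyl)silyl]oxy}-4-methylpent-3-en-1-yl]magnesium F2.
- CuI-catalysed carbomagnesiation of 3 gives the chelate 4-[(3E)-5-{[tert-butyl(dimethyl)silyl]oxy}-4-methylpent-3-en-1-yl]-2,5-dihydro-1,2-oxamagnesole F3.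
- Instead of being coupled in the flask, the chelate is quenched with I2 at −78 °C and the vinyl iodide (2Z)-2-[(3E)-5-{[tert-butyl(dimethyl)silyl]oxy}-4-methylpent-3-en-1-yl]-3-iodoprop-2-en-1-ol F4 is isolated.
- Suzuki–Miyaura vinylation (4,4,5,5-tetramethyl-2-vinyl-1,3,2-dioxaborolane, PdCl2(dppf), Cs2CO3, THF/H2O, 60 °C) gives (2Z)-2-[(3E)-5-{[tert-butyl(dimethyl)silyl]oxy}-4-methylpent-3-en-1-yl]penta-2,4-dien-1-ol F5.
- TBAF in THF removes the silyl group, and the fallback comes back to the route at 7.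

Step 6. The risks are the very electron-poor, base-sensitive vinyl bromide 13 and racemic background ring closure of 15 under the basic coupling conditions. The fallback replaces the cross-coupling by an olefination and sets out from 7, through the same borane 14.
- Iodinolysis of 14 (I2, NaOMe, MeOH/THF, 0 °C) gives (2E,6Z)-6-(3-iodopropylidene)-2-methylhept-2-ene-1,7-diol F6.
- F6 alkylates the sodium salt of tert-butyl (diethoxyphosphoryl)acetate (3 equiv, DMF, 50 °C; the free OH groups are not deprotonated by this stabilised anion) to give tert-butyl (5Z,9E)-2-(diethoxyphosphoryl)-11-hydroxy-6-(hydroxymethyl)-10-methylundeca-5,9-dienoate F7.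
- Horner–Wadsworth–Emmons reaction of F7 with glyoxal 10 (LiCl, DBU, MeCN, 0 °C → rt) and separation of the minor Z-isomer comes back to the route at 15; step 5 is then not needed.

**Further compounds**
F1 | step 2 | tert-butyl{[(2E)-5-bromo-2-methylpent-2-en-1-yl]oxy}dimethylsilane | CC(C)(C)[Si](C)(C)OC/C(C)=C/CCBr
F2 | step 2 | bromo[(3E)-5-{[tert-butyl(dimethyl)silyl]oxy}-4-methylpent-3-en-1-yl]magnesium | CC(C)(C)[Si](C)(C)OC/C(C)=C/CC[Mg]Br
F3 | step 2 | 4-[(3E)-5-{[tert-butyl(dimethyl)silyl]oxy}-4-methylpent-3-en-1-yl]-2,5-dihydro-1,2-oxamagnesole | CC(C)(C)[Si](C)(C)OC/C(C)=C/CCC1=C[Mg]OC1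
F4 | step 2 | (2Z)-2-[(3E)-5-{[tert-butyl(dimethyl)silyl]oxy}-4-methylpent-3-en-1-yl]-3-iodoprop-2-en-1-ol | OC/C(CC/C=C(\C)CO[Si](C)(C)C(C)(C)C)=C\I
F5 | step 2 | (2Z)-2-[(3E)-5-{[tert-butyl(dimethyl)silyl]oxy}-4-methylpent-3-en-1-yl]penta-2,4-dien-1-ol | C=C/C=C(\CO)CC/C=C(\C)CO[Si](C)(C)C(C)(C)C
F6 | step 6 | (2E,6Z)-6-(3-iodopropylidene)-2-methylhept-2-ene-1,7-diol | ICC/C=C(\CO)CC/C=C(\C)CO
F7 | step 6 | tert-butyl (5Z,9E)-2-(diethoxyphosphoryl)-11-hydroxy-6-(hydroxymethyl)-10-methylundeca-5,9-dienoate | CCOP(=O)(OCC)C(CC/C=C(\CO)CC/C=C(\C)CO)C(=O)OC(C)(C)C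
F8 | step 7 | tert-butyl (2RS)-2-{2-[2,5-bis(methoxymethoxy)phenyl]-2-oxoethyl}-6-[(3E)-5-hydroxy-4-methylpent-3-en-1-yl]-2,3,4,7-tetrahydrooxepine-2-carboxylate | C/C(=C\CCC1=CCCC(CC(=O)c2cc(OCOC)ccc2OCOC)(C(=O)OC(C)(C)C)OC1)CO
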